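A direct plan would build the iso-C22 alcohol 20-methylhenicosan-1-ol A5 from three pieces by two successive Li2CuCl4-catalysed Grignard couplings: 1-bromo-3-methylbutane A1 with 1-bromo-6-chlorohexane A2 to 1-chloro-9-methyldecane A3, then the Grignard reagent of A3 with 11-bromoundecan-1-ol A4.
It would end with a 1:1 dehydrative esterification of A5 with unprotected 2,3-dihydroxybenzoic acid A6 under arylboronic acid catalysis.
Weakest is that closing esterification of the free catechol acid: it would rest on an untested catalytic mode at the one convergent, last step. The catechol binds boron so firmly that turnover is doubtful, the carboxyl is deactivated by the hydrogen bond from the ortho hydroxyl, and phenol acylation and air oxidation compete in refluxing toluene.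
Second is the Grignard formation from the primary chloride A3 in the middle of the chain build: magnesium insertion is sluggish, and its Wurtz dimer and reduced alkane are C22/C11 waxes that co-crystallise with A5.
Third is the chain assembly as a whole: a linear, three-piece run-up with a bromide-over-chloride selectivity demand, spent on a plain fatty alcohol, while the arene, the only functionalised part, is simply bought.

Retrosynthetic overview
The benzene ring is made last instead of bought. Its contiguous triad C1(CO2R)–C2(OH)–C3(OH) is cut at the ring bonds C1–C2 and C3–C4: C2, C3 and both phenolic oxygens come from the glycolic-acid-level C2 unit 1,1,2-tris(trimethylsiloxy)ethene; C1, C4, C5, C6 and the ester come from a 2-pyrone-3-carboxylate whose lactone leaves as CO2.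
The fatty ester is placed on the pyrone before the ring exists. The only ring of the target is then closed in the final operation (inverse-demand Diels–Alder, CO2 extrusion, silanol loss) and appears directly as the free catechol: no esterification of a catechol acid, no phenol protection, no step after the sensitive group is unveiled.
The iso-C22 chain is cut once (C6 + C16, both halves commercial), with a bromide-derived Grignard reagent whose own by-products are volatile.

Key step: step 3

Remark: the target is achiral, so no stereocentre has to be set, and the four building blocks of the route are taken as catalogue chemicals.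

Step 1
Reactants: 1 1-bromo-4-methylpentane; 2 16-bromohexadecan-1-ol
Product: 6 20-methylhenicosan-1-ol, via (4-methylpentyl)magnesium bromide 3 (not isolated), via bromomagnesium 16-bromohexadecan-1-olate 4 (not isolated), via bromomagnesium 20-methylhenicosan-1-olate 5 (not isolated)
Conditions: 1 (2.5 equiv), Mg, THF, 40 °C; then 2, Li2CuCl4 (3 mol %), NMP (4 equiv), THF, −10 °C → rt; aq. NH4Cl; recrystallise (acetone)
Reagents that add atoms: none
Why: In this Kochi–Tamura copper-catalysed sp3–sp3 Grignard cross-coupling the first equivalent of 3 only deprotonates 2 to the alkoxide 4, the alkylcuprate formed from further 3 then displaces the primary bromide of 4, and the single C6 + C16 cut completes the iso-C22 chain (3 + 16 = 19 CH2) in one operation with no stereocentre formed.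

Step 2
Reactants: 6 20-methylhenicosan-1-ol; 7 2-oxo-2H-pyran-3-carboxylic acid
Product: 9 20-methylhenicosyl 2-oxo-2H-pyran-3-carboxylate, via 2-oxo-2H-pyran-3-carbonyl chloride 8 (not isolated)
Conditions: 7, (COCl)2 (1.2 equiv), DMF (2 mol %), CH2Cl2, 0 °C → rt; evaporate; then 6 (0.95 equiv), 2,6-lutidine (1.3 equiv), CH2Cl2/PhMe, 0 → 35 °C
Reagents that add atoms: none
Why: Vilsmeier-catalysed acid chloride formation followed by alcoholysis (nucleophilic acyl substitution) should work because the acyl chloride is far more electrophilic than the lactone carbonyl or C6 of the pyrone and the hindered 2,6-lutidine only takes up HCl, so the primary alcohol 6 is acylated without ring opening; no stereocentre is formed.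

Step 3
Reactants: 9 20-methylhenicosyl 2-oxo-2H-pyran-3-carboxylate; 10 1,1,2-tris(trimethylsiloxy)ethene
Product: 14 gentiside A (20-methylhenicosyl 2,3-dihydroxybenzoate), via oxabicyclo[2.2.2]octenone cycloadduct 11 (not isolated), via tris(trimethylsiloxy)cyclohexadiene ester 12 (not isolated), via bis(trimethylsilyl) ether of gentiside A 13 (not isolated)
Conditions: 9, 10 (2.5 equiv), PhMe (0.2 M), 110 °C, sealed tube, Ar, 16 h; then MeOH/THF, citric acid (cat.), rt
Reagents that add atoms: none
Why: Proposed new method: the diene of 9 (pyrone C3=C4–C5=C6, made electron-poor by the lactone carbonyl and the C3 ester) should add the electron-rich ketene bis(silyl) acetal 10 in an inverse-electron-demand Diels–Alder reaction to give the bridged lactone 11, which expels CO2 by cycloreversion to the cyclohexadiene 12; ionisation of the allylic silyl ketal of 12 and loss of the neighbouring proton (net loss of Me3SiOH) aromatise it to 13, whose two aryl silyl ethers are methanolysed to the free catechol 14. The closest known reaction type is the thermal benzannulation of 3-carbomethoxy-2-pyrones with O-alkyl ketene acetals (1,1-dimethoxyethene and its 2-alkoxy congener), which gives 2-alkoxy- and 2,3-dialkoxybenzoates; new is the tris-silyl ketene acetal, which should let the catechol emerge unprotected. The carbocycle is closed by an intermolecular [4+2] cycloaddition that forms the arene bonds C1–C2 (pyrone C3 to the ketal carbon of 10) and C3–C4 (the CH carbon of 10 to pyrone C6). The stereocentres of 11 and 12 form without control and need none, since all are erased on aromatisation. The step needs regioselectivity, secured by matched polarisation (the nucleophilic CH(OSiMe3) carbon of 10 bonds to the electrophilic pyrone C6, so the ketal carbon lands next to the ester), and retention of both oxygens, secured because only the ketal carbon can ionise and only the neighbouring CH(OSiMe3) carries a proton to lose. Toluene is chosen to disfavour the stepwise silyl-transfer (Mukaiyama–Michael) pathway that would stop at an open-chain adduct.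

Compound list
1 | 1-bromo-4-methylpentane | CC(C)CCCBr | starting material
2 | 16-bromohexadecan-1-ol | OCCCCCCCCCCCCCCCCBr | starting material
3 | (4-methylpentyl)magnesium bromide | CC(C)CCC[Mg]Br | intermediate
4 | bromomagnesium 16-bromohexadecan-1-olate | BrCCCCCCCCCCCCCCCCO[Mg]Br | intermediate
5 | bromomagnesium 20-methylhenicosan-1-olate | CC(C)CCCCCCCCCCCCCCCCCCCO[Mg]Br | intermediate
6 | 20-methylhenicosan-1-ol | CC(C)CCCCCCCCCCCCCCCCCCCO | intermediate
7 | 2-oxo-2H-pyran-3-carboxylic acid | OC(=O)C1=CC=COC1=O | starting material
8 | 2-oxo-2H-pyran-3-carbonyl chloride | ClC(=O)C1=CC=COC1=O | intermediate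
9 | 20-methylhenicosyl 2-oxo-2H-pyran-3-carboxylate | CC(C)CCCCCCCCCCCCCCCCCCCOC(=O)C1=CC=COC1=O | intermediate
10 | 1,1,2-tris(trimethylsiloxy)ethene | C[Si](C)(C)OC=C(O[Si](C)(C)C)O[Si](C)(C)C | starting material
11 | 20-methylhenicosyl 3-oxo-7,8,8-tris(trimethylsiloxy)-2-oxabicyclo[2.2.2]oct-5-ene-4-carboxylate (racemic, C7 epimers, stereocentres not controlled) | CC(C)CCCCCCCCCCCCCCCCCCCOC(=O)C12C=CC(OC1=O)C(O[Si](C)(C)C)C2(O[Si](C)(C)C)O[Si](C)(C)C | intermediate
12 | 20-methylhenicosyl 5,6,6-tris(trimethylsiloxy)cyclohexa-1,3-diene-1-carboxylate (racemic) | CC(C)CCCCCCCCCCCCCCCCCCCOC(=O)C1=CC=CC(O[Si](C)(C)C)C1(O[Si](C)(C)C)O[Si](C)(C)C | intermediate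
13 | 20-methylhenicosyl 2,3-bis(trimethylsiloxy)benzoate | CC(C)CCCCCCCCCCCCCCCCCCCOC(=O)c1cccc(O[Si](C)(C)C)c1O[Si](C)(C)C | intermediate
14 | gentiside A, 20-methylhenicosyl 2,3-dihydroxybenzoate (achiral) | CC(C)CCCCCCCCCCCCCCCCCCCOC(=O)c1cccc(O)c1O | target

Total step count: 3. Longest linear sequence: 3 steps (2 → 6 → 9 → 14).

Steps most likely to fail

Step 3 (bears the new-method label). The silyl ketene acetal may react stepwise, with silyl transfer to the pyrone enolate after the first C–C bond (Mukaiyama–Michael addition without ring closure). The cycloaddition may also be slower than thermal decay of 10, or silanol loss from 12 may stall. The fallback uses known chemistry, sets out from 9 and returns at 14. Compound 9 would be heated (PhMe, 110–140 °C) with 1,1,2-trimethoxyethene F1, a known O-alkyl ketene acetal made beforehand by elimination of methanol from commercial glyoxal bis(dimethyl acetal). The established pyrone/ketene acetal benzannulation, with loss of CO2 and methanol, should give 20-methylhenicosyl 2,3-dimethoxybenzoate F2. BBr3 (CH2Cl2, −78 → 0 °C) would then cleave both aryl methyl ethers to 14. The approach changes from a traceless silyl release to a catechol carried as its dimethyl ether and freed in a separate Lewis-acid dealkylation.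

Step 2. The strongly activated pyrone acyl chloride may suffer conjugate addition at C6 or opening of the enol lactone by chloride, base or the alcohol, before or during acylation. The fallback sets out from 6 and 7 and returns at 9. A Mitsunobu esterification (PPh3, diisopropyl azodicarboxylate, THF, 0 °C → rt) would activate the alcohol instead of the acid. The pyrone is then present only as its poorly electrophilic carboxylate, and the ester O–CH2 bond is formed by SN2 displacement at the alcohol carbon. No new isolated compound is made (entry F0).

Step 1. Wurtz-type homocoupling, β-hydride elimination or reduction of the bromide, and precipitation of the magnesium alkoxide may leave hexadecanol-type by-products that are hard to separate from the waxy product. The fallback sets out from 2 and returns at 6 without any organomagnesium step. Compound 2 and PPh3 (MeCN, reflux) would give (16-hydroxyhexadecyl)triphenylphosphonium bromide F3. Double deprotonation with NaN(SiMe3)2 (2.1 equiv, THF, −78 → 0 °C) and Wittig olefination with commercial 4-methylpentanal would give (Z)-20-methylhenicos-16-en-1-ol F4, whose alkene geometry is irrelevant. Hydrogenation (H2, Pd on carbon, EtOAc) would give 6.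

Further compounds
F1 | step 3 | 1,1,2-trimethoxyethene | COC=C(OC)OC
F2 | step 3 | 20-methylhenicosyl 2,3-dimethoxybenzoate | CC(C)CCCCCCCCCCCCCCCCCCCOC(=O)c1cccc(OC)c1OC
F0 | step 2 | none | none
F3 | step 1 | (16-hydroxyhexadecyl)triphenylphosphonium bromide | OCCCCCCCCCCCCCCCC[P+](c1ccccc1)(c1ccccc1)c1ccccc1.[Br-]
F4 | step 1 | (Z)-20-methylhenicos-16-en-1-ol | CC(C)CC/C=C\CCCCCCCCCCCCCCCO
A1 | direct plan | 1-bromo-3-methylbutane | CC(C)CCBr
A2 | direct plan | 1-bromo-6-chlorohexane | ClCCCCCCBr
A3 | direct plan | 1-chloro-9-methyldecane | CC(C)CCCCCCCCCl
A4 | direct plan | 11-bromoundecan-1-ol | OCCCCCCCCCCCBr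
A5 | direct plan | 20-methylhenicosan-1-ol | CC(C)CCCCCCCCCCCCCCCCCCCO
A6 | direct plan | 2,3-dihydroxybenzoic acid | OC(=O)c1cccc(O)c1O
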